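If each L begins one chain, the average chain length is the X reacted divided by the L charged, so I started from that ratio for epsilon and delta.

common to all: X 0.25 M; G 4.2 mM

| run | L | remark | time |
|---|---|---|---|
| noon | 1.5 mol% | run made earlier |  |
| autumn | 2 mol% | run made earlier |  |
| epsilon | 1.6 mol% |  | 12 h |
| delta | 1 mol% |  | 12 h |

- noon (time / h: Z / %, X / %): 3.00: 39, 65; 6.00: 58, 40; 10.0: 80, 23; 12.0: 83, 16
- autumn (time / h: Z / %, X / %): 3.00: 46, 54; 6.00: 70, 28; 10.0: 83, 13; 12.0: 90, 7

(each reading ± 1.5 percentage points)

1. which of the two ends with the longer chains by the average number of monomer units in a chain (chains begun, living or dead) ("neither" if they lie within 10%) (epsilon / delta / neither)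
2. average number of monomer units in a chain (chains begun, living or dead) at the end, epsilon
3. average number of monomer units in a chain (chains begun, living or dead) at the end, delta

- the average divides the monomer in chains by the number of chains begun, living and dead together
- the earlier runs do not show the number of chains; that part of a forecast is a guess

X adds to growing chains and becomes Z. In both earlier runs the logarithm of X fell steadily with time, which is pseudo-first-order behaviour, so I read one rate constant from the last reading of each run. Dividing it by the L charged gave a pace per L:

noon: 40.7 /M/h
autumn: 44.3 /M/h
mean: 42.5 /M/h

With this mean I reckoned the share of X reacted by 12 h, and divided it by the loading of L: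

epsilon: 87.0% reacted, 54.4 units per L
delta: 72.1% reacted, 72.1 units per L

I called this ratio the units per L charged. Delta stood higher, because its loading of L was lower, and this outweighed its lower conversion.

Then I followed one L to its fork, with G as the open question: G might take an L before it began a chain, or G might begin chains of its own. An L lost in this way would raise the true length above the units per L, and chains begun by G would lower it. The runs did not show the number of chains, so I could not size this.

The forecast chose delta, with 50 for epsilon (range 28 to 70) and 62 for delta (range 30 to 95), both below my ratios . Its verdict was: “This is a guess, but delta is favoured.”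

The flasks gave delta as the longer, with 62.7 for epsilon and 82.2 for delta.

    X + L → D + Z (k = 0.0320 /M/s)
    X + D → Z + D, rate k2*[D]*[X] (k = 0.0130 /M/s)
    L + G → J (k = 0.300 /M/s)
    X + L → E (k = 8.40 × 10⁻⁴ /M/s)

At the start of epsilon, one L reacted with X at 0.00800 /s and with G at 0.00126 /s, a rate well below the first. Of these two rates, X took 86.4% at that moment. Epsilon's length stood at 1.15 times my 54.4 units per L. A neighbour of delta with 0.25 mol% of L reached 25.8% Z, which is 103 units per L. Multiplied by that factor this gives 119, and the neighbour's simulated length is 122.

Readings and results were generated by integration with made-up constants, noise included.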